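**Plan**
- Retrosynthesis: the three phenols are masked as benzyl ethers; ring C is opened at O1–C2 (cyclodehydration) to a 2‑methoxy‑1,3‑diketone; the diketone is cut at both C4a–C4 and C4–C3, so that C4 becomes carbon monoxide.
- Enabling feature: the C4 carbonyl of the pyranone (ring C) sits between the aromatic C4a of ring A and the enolisable, methoxylated C3, which is the array aryl iodide / CO / ketone enolate.
- Forward: the ring‑A iodide (4 steps) and the ring‑B methoxymethyl ketone (5 steps) are made separately and joined with CO into the open C6–C3–C6 chain; ring C then closes under acid through the only unmasked phenol, and hydrogenolysis frees the three hydroxyls.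
- Stereochemistry: the target is an achiral, planar flavone. The only sp3 stereocentre on the way (the carbon between the two carbonyls) is racemic, enolisable and erased on aromatisation.

Key step: step 10

Remark: the target SMILES carries no stereodescriptor and the molecule has no stereogenic element, so "single enantiomer" requires no control.
Remark: N,2‑dimethoxy‑N‑methylacetamide is taken as a catalogue reagent.

**Step 1**
Reactants: 1 3‑hydroxy‑4,5‑dimethoxybenzaldehyde
Product: 2 3,4‑dimethoxy‑5‑(methoxymethoxy)benzaldehyde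
Conditions: MOMCl, K2CO3, acetone, 0 °C to rt
Reagents that add atoms: chloromethyl methyl ether (MOMCl), COCCl
Why: Williamson‑type O‑alkylation of the phenoxide with the reactive α‑chloro ether; the aldehyde is inert to carbonate.

**Step 2**
Reactants: 2 3,4‑dimethoxy‑5‑(methoxymethoxy)benzaldehyde
Product: 4 3,4‑dimethoxy‑5‑(methoxymethoxy)phenol, via aryl formate 3 (not isolated)
Conditions: mCPBA, CH2Cl2, 0 °C to rt; then K2CO3 (cat.), MeOH, rt
Reagents that add atoms: 3‑chloroperoxybenzoic acid (mCPBA), OOC(=O)c1cccc(Cl)c1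
Why: Baeyer–Villiger (Dakin‑type) oxidation in which the 3,4,5‑trioxygenated aryl group migrates in preference to hydride, as with 3,4,5‑trimethoxybenzaldehyde; the formate is methanolysed under mild base that leaves the MOM acetal intact.

**Step 3**
Reactants: 4 3,4‑dimethoxy‑5‑(methoxymethoxy)phenol
Product: 5 5‑(benzyloxy)‑1,2‑dimethoxy‑3‑(methoxymethoxy)benzene
Conditions: BnBr, K2CO3, DMF, rt
Reagents that add atoms: benzyl bromide, BrCc1ccccc1
Why: Williamson ether synthesis on an unhindered phenoxide.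

**Step 4**
Reactants: 5 5‑(benzyloxy)‑1,2‑dimethoxy‑3‑(methoxymethoxy)benzene
Product: 7 1‑(benzyloxy)‑2‑iodo‑4,5‑dimethoxy‑3‑(methoxymethoxy)benzene, via aryllithium 6 (not isolated)
Conditions: n‑BuLi, TMEDA, THF, −20 °C; then I2, −78 °C to rt
Reagents that add atoms: iodine, II
Why: directed ortho‑metalation at the C–H flanked by OMOM and OBn, as in the 2‑lithiation of 1,3‑dialkoxybenzenes; MOM is a stronger director than the methoxy group flanking the other free position, and iodinolysis of the aryllithium is ipso.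

**Step 5**
Reactants: 8 2,4‑dihydroxybenzaldehyde
Product: 9 2,4‑bis(benzyloxy)benzaldehyde
Conditions: BnBr (2.2 equiv), K2CO3, DMF, 60 °C
Reagents that add atoms: benzyl bromide, BrCc1ccccc1
Why: double Williamson etherification; warming overcomes the hydrogen‑bonded 2‑hydroxyl.

**Step 6**
Reactants: 9 2,4‑bis(benzyloxy)benzaldehyde
Product: 11 2,4‑bis(benzyloxy)phenol, via aryl formate 10 (not isolated)
Conditions: mCPBA, CH2Cl2, rt; then K2CO3 (cat.), MeOH, rt
Reagents that add atoms: 3‑chloroperoxybenzoic acid (mCPBA), OOC(=O)c1cccc(Cl)c1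
Why: Baeyer–Villiger (Dakin‑type) oxidation; the ortho and para benzyloxy groups strongly favour aryl migration, and the formate is cleaved by methanolysis.

**Step 7**
Reactants: 11 2,4‑bis(benzyloxy)phenol
Product: 12 2,4‑bis(benzyloxy)‑1‑methoxybenzene
Conditions: MeI, K2CO3, acetone, reflux
Reagents that add atoms: iodomethane, CI
Why: Williamson O‑methylation of the phenoxide.

**Step 8**
Reactants: 12 2,4‑bis(benzyloxy)‑1‑methoxybenzene
Product: 13 1,5‑bis(benzyloxy)‑2‑bromo‑4‑methoxybenzene
Conditions: NBS, MeCN, 0 °C to rt, dark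
Reagents that add atoms: N‑bromosuccinimide, O=C1CCC(=O)N1Br
Why: electrophilic aromatic bromination at the only position that is para to one benzyloxy group and ortho to the other without lying between them, the pattern by which 1,2,4‑trialkoxybenzenes brominate at C5.

**Step 9**
Reactants: 13 1,5‑bis(benzyloxy)‑2‑bromo‑4‑methoxybenzene; 14 N,2‑dimethoxy‑N‑methylacetamide
Product: 17 1‑[2,4‑bis(benzyloxy)‑5‑methoxyphenyl]‑2‑methoxyethan‑1‑one, via aryllithium 15 (not isolated), via tetrahedral lithium adduct 16 (not isolated)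
Conditions: n‑BuLi, THF, −78 °C; then 14, −78 to 0 °C; aqueous quench
Reagents that add atoms: none
Why: bromine–lithium exchange at −78 °C is faster than benzylic deprotonation, and the Weinreb ketone synthesis stops at the chelated tetrahedral adduct, so that neither over‑addition nor enolisation of the α‑methoxy ketone occurs before the quench.

**Step 10**
Reactants: 7 1‑(benzyloxy)‑2‑iodo‑4,5‑dimethoxy‑3‑(methoxymethoxy)benzene; 17 1‑[2,4‑bis(benzyloxy)‑5‑methoxyphenyl]‑2‑methoxyethan‑1‑one; 18 carbon monoxide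
Product: 19 1‑[6‑(benzyloxy)‑3,4‑dimethoxy‑2‑(methoxymethoxy)phenyl]‑3‑[2,4‑bis(benzyloxy)‑5‑methoxyphenyl]‑2‑methoxypropane‑1,3‑dione (racemic, enolisable)
Conditions: Pd(dba)2 (5 mol %), Xantphos (5 mol %), K3PO4 (3 equiv), CO (1 atm), 17 (1.2 equiv), 1,4‑dioxane, 80 °C; then aq. NH4Cl
Reagents that add atoms: none
Why: Pd(0)/Xantphos adds oxidatively to the C–I bond of 7, CO inserts to give the 2,6‑dialkoxyaroyl–Pd(II) species, the potassium enolate of 17 (its α‑CH2 acidified by the α‑methoxy group and the aryl ketone) replaces iodide on palladium, and C–C reductive elimination releases the 2‑methoxy‑1,3‑diketone, so that C4a–C4 and C4–C3 of the flavone form in one operation. The closest known reaction is the palladium‑catalysed carbonylative α‑arylation of aryl alkyl ketones with aryl iodides to 1,3‑diketones, applied here to an α‑alkoxy ketone and a doubly ortho‑substituted iodide. No ring is closed in this step; ring C is deliberately left open until step 11. The carbon between the two carbonyls is a stereocentre only formally: it forms racemic, is enolised at once as the diketonate and disappears on aromatisation, so no element of control is needed. The step needs carbonylative coupling to outrun direct α‑arylation and proto‑deiodination; the two ortho alkoxy groups of 7 secure this, because they retard enolate coupling at the crowded aryl–Pd centre while migratory insertion of CO relieves that crowding and is fast under a CO atmosphere. It also needs C‑ over O‑acylation and mono‑acylation, both favoured because the product is withdrawn as its stable potassium diketonate, which no longer acts as a nucleophile.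

**Step 11**
Reactants: 19 1‑[6‑(benzyloxy)‑3,4‑dimethoxy‑2‑(methoxymethoxy)phenyl]‑3‑[2,4‑bis(benzyloxy)‑5‑methoxyphenyl]‑2‑methoxypropane‑1,3‑dione
Product: 22 5‑(benzyloxy)‑2‑[2,4‑bis(benzyloxy)‑5‑methoxyphenyl]‑3,7,8‑trimethoxy‑4H‑chromen‑4‑one, via free phenol diketone 20 (not isolated), via cyclic hemiketal 21 (not isolated)
Conditions: HCl (3 M in MeOH), THF, 50 °C
Reagents that add atoms: none
Why: acid‑catalysed acetal cleavage of the MOM ether, then cyclodehydration (6‑exo‑trig hemiketalisation onto the B‑ring carbonyl and loss of water to the aromatic 4‑pyranone), the classical closing step of 1‑(2‑hydroxyaryl)‑1,3‑diketone flavone syntheses; the benzyl ethers resist methanolic HCl, so only the C8a oxygen can close.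

**Step 12**
Reactants: 22 5‑(benzyloxy)‑2‑[2,4‑bis(benzyloxy)‑5‑methoxyphenyl]‑3,7,8‑trimethoxy‑4H‑chromen‑4‑one
Product: 23 5,2',4'‑trihydroxy‑3,7,8,5'‑tetramethoxyflavone
Conditions: H2 (1 atm), 10 % Pd/C, EtOAc–MeOH, rt; filtration under argon
Reagents that add atoms: none
Why: catalytic hydrogenolysis of aryl benzyl ethers; the tetrasubstituted, vinylogous‑ester C2=C3 bond of a 3‑methoxyflavone should not be reduced at atmospheric pressure.

**Compound list**
1 | 3‑hydroxy‑4,5‑dimethoxybenzaldehyde | COc1cc(C=O)cc(O)c1OC | starting material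
2 | 3,4‑dimethoxy‑5‑(methoxymethoxy)benzaldehyde | COCOc1cc(C=O)cc(OC)c1OC | intermediate
3 | 3,4‑dimethoxy‑5‑(methoxymethoxy)phenyl formate | COCOc1cc(OC=O)cc(OC)c1OC | intermediate
4 | 3,4‑dimethoxy‑5‑(methoxymethoxy)phenol | COCOc1cc(O)cc(OC)c1OC | intermediate
5 | 5‑(benzyloxy)‑1,2‑dimethoxy‑3‑(methoxymethoxy)benzene | COCOc1cc(OCc2ccccc2)cc(OC)c1OC | intermediate
6 | [6‑(benzyloxy)‑3,4‑dimethoxy‑2‑(methoxymethoxy)phenyl]lithium | COCOc1c([Li])c(OCc2ccccc2)cc(OC)c1OC | intermediate
7 | 1‑(benzyloxy)‑2‑iodo‑4,5‑dimethoxy‑3‑(methoxymethoxy)benzene | COCOc1c(I)c(OCc2ccccc2)cc(OC)c1OC | intermediate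
8 | 2,4‑dihydroxybenzaldehyde | O=Cc1ccc(O)cc1O | starting material
9 | 2,4‑bis(benzyloxy)benzaldehyde | O=Cc1ccc(OCc2ccccc2)cc1OCc1ccccc1 | intermediate
10 | 2,4‑bis(benzyloxy)phenyl formate | O=COc1ccc(OCc2ccccc2)cc1OCc1ccccc1 | intermediate
11 | 2,4‑bis(benzyloxy)phenol | Oc1ccc(OCc2ccccc2)cc1OCc1ccccc1 | intermediate
12 | 2,4‑bis(benzyloxy)‑1‑methoxybenzene | COc1ccc(OCc2ccccc2)cc1OCc1ccccc1 | intermediate
13 | 1,5‑bis(benzyloxy)‑2‑bromo‑4‑methoxybenzene | COc1cc(Br)c(OCc2ccccc2)cc1OCc1ccccc1 | intermediate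
14 | N,2‑dimethoxy‑N‑methylacetamide | COCC(=O)N(C)OC | starting material
15 | [2,4‑bis(benzyloxy)‑5‑methoxyphenyl]lithium | COc1cc([Li])c(OCc2ccccc2)cc1OCc1ccccc1 | intermediate
16 | lithium 1‑[2,4‑bis(benzyloxy)‑5‑methoxyphenyl]‑2‑methoxy‑1‑[methoxy(methyl)amino]ethan‑1‑olate | [Li+].COCC([O-])(N(C)OC)c1cc(OC)c(OCc2ccccc2)cc1OCc1ccccc1 | intermediate
17 | 1‑[2,4‑bis(benzyloxy)‑5‑methoxyphenyl]‑2‑methoxyethan‑1‑one | COCC(=O)c1cc(OC)c(OCc2ccccc2)cc1OCc1ccccc1 | intermediate
18 | carbon monoxide | [C-]#[O+] | starting material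
19 | 1‑[6‑(benzyloxy)‑3,4‑dimethoxy‑2‑(methoxymethoxy)phenyl]‑3‑[2,4‑bis(benzyloxy)‑5‑methoxyphenyl]‑2‑methoxypropane‑1,3‑dione | COCOc1c(C(=O)C(OC)C(=O)c2cc(OC)c(OCc3ccccc3)cc2OCc2ccccc2)c(OCc2ccccc2)cc(OC)c1OC | intermediate
20 | 1‑[6‑(benzyloxy)‑2‑hydroxy‑3,4‑dimethoxyphenyl]‑3‑[2,4‑bis(benzyloxy)‑5‑methoxyphenyl]‑2‑methoxypropane‑1,3‑dione | Oc1c(C(=O)C(OC)C(=O)c2cc(OC)c(OCc3ccccc3)cc2OCc2ccccc2)c(OCc2ccccc2)cc(OC)c1OC | intermediate
21 | 5‑(benzyloxy)‑2‑[2,4‑bis(benzyloxy)‑5‑methoxyphenyl]‑2‑hydroxy‑3,7,8‑trimethoxy‑2,3‑dihydro‑4H‑chromen‑4‑one (diastereomer mixture) | COC1C(=O)c2c(OCc3ccccc3)cc(OC)c(OC)c2OC1(O)c1cc(OC)c(OCc2ccccc2)cc1OCc1ccccc1 | intermediate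
22 | 5‑(benzyloxy)‑2‑[2,4‑bis(benzyloxy)‑5‑methoxyphenyl]‑3,7,8‑trimethoxy‑4H‑chromen‑4‑one | COc1cc(-c2oc3c(OC)c(OC)cc(OCc4ccccc4)c3c(=O)c2OC)c(OCc2ccccc2)cc1OCc1ccccc1 | intermediate
23 | 5,2',4'‑trihydroxy‑3,7,8,5'‑tetramethoxyflavone [2‑(2,4‑dihydroxy‑5‑methoxyphenyl)‑5‑hydroxy‑3,7,8‑trimethoxy‑4H‑chromen‑4‑one] | COc1cc(-c2oc3c(OC)c(OC)cc(O)c3c(=O)c2OC)c(O)cc1O | target

**Step count and risks**
Total steps: 12. Longest linear sequence: 8 (steps 5–9, then 10, 11, 12).

Step 10 (most at risk). Capture of the crowded aroyl–palladium species by the substituted enolate may be slow, so that decarbonylation with direct α‑arylation, proto‑deiodination or O‑acylation take over. The fallback sets out from 5 and 17 and returns at 19; it forms the same two bonds one after the other with stoichiometric reagents. Arene 5 is lithiated as in step 4 and the aryllithium 6 is quenched with CO2 to give, after buffered acidification, 6‑(benzyloxy)‑3,4‑dimethoxy‑2‑(methoxymethoxy)benzoic acid F1. This acid is converted under neutral conditions with 1‑chloro‑N,N,2‑trimethylprop‑1‑en‑1‑amine in CH2Cl2 into 6‑(benzyloxy)‑3,4‑dimethoxy‑2‑(methoxymethoxy)benzoyl chloride F2. Ketone 17 is then C‑acylated with F2 under soft enolisation (MgBr2·OEt2, i‑Pr2NEt, CH2Cl2), a Claisen‑type acylation that should give diketone 19.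

Step 4. n‑BuLi may remove a benzylic proton of the benzyl ether (with subsequent [1,2]‑Wittig rearrangement), or metalate the other flanked position, between the benzyloxy and the neighbouring methoxy group. The fallback sets out from 4 and returns at 7; iodine is introduced before the benzyl group, under a stronger director. Phenol 4 is carbamoylated (ClCONEt2, K2CO3, MeCN) to 3,4‑dimethoxy‑5‑(methoxymethoxy)phenyl diethylcarbamate F3. s‑BuLi/TMEDA in THF at −78 °C lithiates the position flanked by the carbamate and the OMOM group to give [6‑(diethylcarbamoyloxy)‑3,4‑dimethoxy‑2‑(methoxymethoxy)phenyl]lithium F4. This is quenched at −78 °C with I2 to 2‑iodo‑4,5‑dimethoxy‑3‑(methoxymethoxy)phenyl diethylcarbamate F5. Hydrolysis (NaOH, EtOH, reflux) gives 2‑iodo‑4,5‑dimethoxy‑3‑(methoxymethoxy)phenol F6, and benzylation (BnBr, K2CO3, DMF) gives 7.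

Step 11. Under protic acid the benzyl ether ortho to the A‑ring carbonyl may be lost before ring closure, so that the ring closes through the wrong oxygen, or the diketone may undergo acid‑catalysed methanolysis (retro‑Claisen) before it cyclises. The fallback sets out from 19 and returns at 22; the cascade is split into two separate reactions of different type. The MOM group alone is removed with ZnBr2/n‑PrSH in CH2Cl2 at 0 °C, a thiol‑assisted Lewis‑acid cleavage in an aprotic, non‑nucleophilic medium, and phenol 20 (in equilibrium with hemiketal 21) is isolated. Dehydration is then carried out on its own in buffered AcOH/NaOAc at 100 °C to give 22. No new compound arises.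

**Further compounds**
F1 | step 10 | 6‑(benzyloxy)‑3,4‑dimethoxy‑2‑(methoxymethoxy)benzoic acid | COCOc1c(C(=O)O)c(OCc2ccccc2)cc(OC)c1OC
F2 | step 10 | 6‑(benzyloxy)‑3,4‑dimethoxy‑2‑(methoxymethoxy)benzoyl chloride | COCOc1c(C(=O)Cl)c(OCc2ccccc2)cc(OC)c1OC
F3 | step 4 | 3,4‑dimethoxy‑5‑(methoxymethoxy)phenyl diethylcarbamate | COCOc1cc(OC(=O)N(CC)CC)cc(OC)c1OC
F4 | step 4 | [6‑(diethylcarbamoyloxy)‑3,4‑dimethoxy‑2‑(methoxymethoxy)phenyl]lithium | COCOc1c([Li])c(OC(=O)N(CC)CC)cc(OC)c1OC
F5 | step 4 | 2‑iodo‑4,5‑dimethoxy‑3‑(methoxymethoxy)phenyl diethylcarbamate | COCOc1c(I)c(OC(=O)N(CC)CC)cc(OC)c1OC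
F6 | step 4 | 2‑iodo‑4,5‑dimethoxy‑3‑(methoxymethoxy)phenol | COCOc1c(I)c(O)cc(OC)c1OC
F0 | step 11 | none | none
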